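At early times the two earlier runs look alike as fractions of their charge, with 11% in chains in north and 13% in north-west at 4.00 min, and from them I have to reckon where amber and violet end.

| setting | north | north-west | amber | violet |
|---|---|---|---|---|
| free monomer | 0.059 M | 0.090 M | 0.050 M | 0.080 M |
| initiator | 5 mM | 5 mM | 5.0 mM | 5.0 mM |
| remark | run made earlier | run made earlier |  |  |
| time |  |  | 30 min | 30 min |

| run | time / min | monomer in chains / % | free monomer / % |
|---|---|---|---|
| north | 1.33 | 7 | 98 |
| north | 2.00 | 8 | 95 |
| north | 3.00 | 11 | 89 |
| north | 4.00 | 11 | 84 |
| north | 6.00 | 19 | 75 |
| north | 10.0 | 26 | 69 |
| north | 15.0 | 35 | 62 |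
| north-west | 0.833 | 3 | 99 |
| north-west | 2.50 | 9 | 89 |
| north-west | 4.00 | 13 | 85 |
| north-west | 6.00 | 17 | 76 |
| north-west | 10.0 | 23 | 71 |
| north-west | 12.0 | 24 | 66 |
| north-west | 15.0 | 25 | 69 |

(standard deviation of a reading: 2 percentage points)

- the average divides the monomer in chains by the number of chains begun, living and dead together
- the analysis behind the earlier runs scatters by 2 percentage points, standard deviation
- the earlier runs do not show the number of chains; that part of a forecast is a guess

- which of the two ends with the longer chains by the average number of monomer units in a chain (chains begun, living or dead) ("neither" if they lie within 10%) (amber / violet / neither)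
- average number of monomer units in a chain (chains begun, living or dead) at the end, amber
- average number of monomer units in a chain (chains begun, living or dead) at the end, violet

Later the two runs part: north-west reads 23%, 24% and 25% from 10.0 min to 15.0 min, flat within the scatter of 2 percentage points, while north climbs from 26% to 35% over the same stretch. So I multiply the fraction in chains by the free monomer charged and divide by the initiator charged, and the last reading of north-west gives 4.50, the yield per initiator, meaning units in chains per initiator charged, with north at 4.13 at its last reading and still rising. I freeze this yield for amber and violet, which carry the same initiator charge, so I expect amber to end with 45.0% of its free monomer in chains and violet with 28.1%. The length is the yield divided by the fraction of initiator that begins a chain, and since the runs do not show that fraction, I guess it near one; this is my weak link. Both flasks then come to about 4.50 units, so I commit to "neither".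

The forecast differs from this reckoning: it gives 5 (from 4 to 9) for amber and 6.5 (from 5.2 to 12) for violet, takes a conversion limit “slightly lower at higher charge”, and names violet as longer.

The flask gives 4.49 for amber and 4.68 for violet, so the answer is neither.

    free monomer + living end → monomer in chains + living end, rate k1*[living end]*[free monomer] (k = 17.0 L mol⁻¹ min⁻¹)
    initiator → spent initiator A (k = 0.0100 min⁻¹)
    living end + free monomer → dead end B (k = 4.60 L mol⁻¹ min⁻¹)
    free monomer → uncatalysed product (k = 0.00170 min⁻¹)
    free monomer + initiator → living end + monomer in chains (k = 4.50 L mol⁻¹ min⁻¹)

At 30.0 min amber's yield is 4.21; 1.11% of its initiator remains and spent initiator A holds 5.13%, so 93.8% began chains, and yield over that fraction gives 4.49. In the neighbour like violet but with 0.020 M of initiator, the frozen yield asks for 0.0900 M of monomer in chains, more than the 0.080 M charged, whose ratio to the initiator is 4.00. There free monomer is the limiting reagent, down to 1.85%, the yield is 3.24 and the length 3.75.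

All runs were generated by integration for substances that don't exist; the scatter is artificial.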